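The macrocycle is opened at C1–C2. C1 is the chain carbon on ring B (the gallic-type ring whose central oxygen is the ether bridge) and C14 is the one on ring A (the 1,3,5-substituted monophenol). The feature exploited is that C1, a secondary benzylic carbinol and the sole stereocentre, is an endocyclic atom of the 22-membered ring followed by thirteen bare methylenes. Intramolecular addition of an (E)-alkenylzinc to the ring B formyl group under a chiral amino alcohol thus forms C1–C2, closes the ring and fixes (R)-C1 at once. The precursor is the open tri-O-benzyl diaryl ether with CHO on ring B and a tridec-12-ynyl chain on ring A.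

Key step: step 7

Assumption: the sense of induction is inferred from this ligand family with benzaldehyde, where the (2S)-(−)-amino alcohol leads to Si-face attack. The (2R)-(+)-enantiomer is therefore assigned to Re-face attack and (R)-C1 (O > ring B carbon > C2 > H). The antipodal ligand would be used should the assignment prove reversed.

Step 1
Reactants: 1 syringaldehyde (4-hydroxy-3,5-dimethoxybenzaldehyde); 2 (3-bromo-5-methoxyphenyl)boronic acid
Product: 3 4-(3-bromo-5-methoxyphenoxy)-3,5-dimethoxybenzaldehyde
Conditions: Cu(OAc)2 (1 equiv, reoxidised by air), pyridine (5 equiv), 4 Å MS, CH2Cl2, dry air, rt; 2 in excess (2 equiv)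
Reagents that add atoms: none
Why: Chan–Lam–Evans oxidative C–O coupling, in which the fairly acidic di-ortho-substituted phenol binds divalent copper, the boronic acid transmetalates and reductive elimination from trivalent copper (O2 as terminal oxidant) should give the crowded diaryl ether at room temperature; ring B is bought with its central OH already free, so no regioselective protection of a pyrogallol is needed, the small methoxy groups keep the phenol accessible, and ring A can couple only at C–B because C–Br and CHO are inert here.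

Step 2
Reactants: 3 4-(3-bromo-5-methoxyphenoxy)-3,5-dimethoxybenzaldehyde
Product: 4 4-(3-bromo-5-hydroxyphenoxy)-3,5-dihydroxybenzaldehyde
Conditions: BBr3 (5 equiv), CH2Cl2, −78 °C → rt; then ice/H2O
Reagents that add atoms: none
Why: BBr3-mediated aryl methyl ether cleavage, in which boron coordinates each methoxy oxygen and bromide attacks the methyl carbon by SN2; it is placed before any alkyne or carbinol exists, so the only other functions are the diaryl ether, the aryl bromide and (after hydrolysis) the aldehyde, all of which tolerate the reagent.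

Step 3
Reactants: 4 4-(3-bromo-5-hydroxyphenoxy)-3,5-dihydroxybenzaldehyde
Product: 5 3,5-bis(benzyloxy)-4-[3-(benzyloxy)-5-bromophenoxy]benzaldehyde
Conditions: BnBr (3.5 equiv), K2CO3, DMF, rt → 50 °C
Reagents that add atoms: benzyl bromide, BrCc1ccccc1
Why: Williamson ether synthesis (SN2 of the three phenoxides on benzyl bromide) installs the one phenol protecting group that is inert to aqueous base, acetylide, dilute acid, Cy2BH, Et2Zn and diimide and still leaves under neutral conditions at the end.

Step 4
Reactants: 5 3,5-bis(benzyloxy)-4-[3-(benzyloxy)-5-bromophenoxy]benzaldehyde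
Product: 6 2-{3,5-bis(benzyloxy)-4-[3-(benzyloxy)-5-bromophenoxy]phenyl}-1,3-dioxolane
Conditions: HOCH2CH2OH (5 equiv), p-TsOH·H2O (5 mol%), toluene, reflux, Dean–Stark trap
Reagents that add atoms: ethylene glycol, OCCO
Why: Acid-catalysed acetalisation driven by azeotropic removal of water masks the formyl group as a base-stable 1,3-dioxolane for the borane and acetylide chemistry of the next two steps, while the benzyl ethers and the aryl bromide are unaffected.

Step 5
Reactants: 6 2-{3,5-bis(benzyloxy)-4-[3-(benzyloxy)-5-bromophenoxy]phenyl}-1,3-dioxolane; 7 11-bromoundec-1-ene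
Product: 9 2-{3,5-bis(benzyloxy)-4-[3-(benzyloxy)-5-(11-bromoundecyl)phenoxy]phenyl}-1,3-dioxolane, via 9-(11-bromoundecyl)-9-BBN 8 (not isolated)
Conditions: 7 (1.3 equiv), 9-BBN-H (1.25 equiv), THF, 0 °C → rt; then 6, PdCl2(dppf) (5 mol%), 3 M aq K3PO4, THF, 60 °C
Reagents that add atoms: 9-borabicyclo[3.3.1]nonane (9-BBN-H), B1C2CCCC1CCC2 (its boron cage is found in 8 only; 9 keeps just its hydrogen)
Why: 9-BBN-H adds anti-Markovnikov to the terminal alkene without touching the primary C–Br bond, and the B-alkyl Suzuki–Miyaura coupling (oxidative addition of zerovalent palladium into the aryl C–Br bond, base-assisted alkyl transfer from boron, reductive elimination outrunning β-hydride elimination on the wide-bite-angle dppf complex) joins C14 to ring A, the sp3 C–Br bond being inert to this catalyst and the dioxolane shielding the formyl carbon from residual B–H.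

Step 6
Reactants: 9 2-{3,5-bis(benzyloxy)-4-[3-(benzyloxy)-5-(11-bromoundecyl)phenoxy]phenyl}-1,3-dioxolane
Product: 11 3,5-bis(benzyloxy)-4-[3-(benzyloxy)-5-(tridec-12-yn-1-yl)phenoxy]benzaldehyde (the ynal), via dioxolane-protected alkyne 10 (not isolated)
Conditions: HC≡CLi·H2NCH2CH2NH2 (3 equiv), DMSO/THF, 0 °C → rt; aqueous extraction; crude 10 in THF/2 M HCl, rt
Reagents that add atoms: lithium acetylide–ethylenediamine complex, [Li+].[C-]#C.NCCN; water, O
Why: SN2 alkylation of lithium acetylide by the primary bromide in a dipolar aprotic medium adds the last two carbons (future C3 and C2), and acid-catalysed acetal hydrolysis of the crude dioxolane then releases the aldehyde under conditions that leave benzyl ethers, diaryl ether and terminal alkyne untouched.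

Step 7
Reactants: 11 3,5-bis(benzyloxy)-4-[3-(benzyloxy)-5-(tridec-12-yn-1-yl)phenoxy]benzaldehyde
Product: 14 tri-O-benzyl (1R,2E)-2,3-didehydrogravicycle (22-membered allylic alcohol), via alkenyl(dicyclohexyl)borane aldehyde 12 (not isolated), via alkenyl(ethyl)zinc aldehyde 13 (not isolated)
Conditions: Cy2BH (1.05 equiv, made in the flask from cyclohexene and BH3·SMe2), toluene, 0 °C → rt, about 1 h; solution of 12 diluted with toluene and added by syringe pump over 6–8 h to Et2Zn (1.5 equiv) and (2R)-(+)-3-exo-(dimethylamino)isoborneol (10 mol%) in toluene (final about 2 mM), 0 °C; sat. aq NH4Cl; Et3N-deactivated silica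
Reagents that add atoms: dicyclohexylborane, B(C1CCCCC1)C1CCCCC1 (in 12 only); diethylzinc, CC[Zn]CC (in 13 only); 14 keeps only hydrogen from them
Why: Cy2BH delivers H and B to the same side of the triple bond with boron on the unsubstituted carbon (future C2), giving (E)-alkenylborane 12; alkenyl/ethyl swap between boron and zinc turns it into the more nucleophilic 13, and the ethylzinc aminoalkoxide generated from the ligand ties 13 and the formyl oxygen together in a dinuclear zinc assembly from which the alkenyl carbon migrates to the carbonyl carbon. The closest known reaction type is the amino-alcohol-catalysed enantioselective alkenylzinc addition to aldehydes in its intramolecular form, which has already closed macrocyclic (E)-allylic alcohols from ω-alkynals. The 22-membered ring closes by a formally 22-exo-trig carbonyl 1,2-addition (C2 attacks C1, oxygen stays outside, C2=C3 ends up endocyclic), and syringe-pump addition keeps the stationary concentration of 13 so low that unimolecular closure should beat chain growth. C1 is set purely by reagent control, the (2R)-ligand being expected to open the Re face of the aryl aldehyde and give (R), with no resident stereocentre to oppose it. Chemoselectivity requires that the hindered borane consume the 1-alkyne before it touches CHO, which is helped by one equivalent of reagent, low temperature and the para aryloxy donor that lowers the electrophilicity of the formyl group, and that alkenyl leave zinc faster than ethyl, as sp2 groups normally do. The two ring B benzyloxy groups sit meta to the aldehyde, so they neither crowd nor chelate the reacting carbonyl, and all ethers are inert to borane and organozinc.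

Step 8
Reactants: 14 tri-O-benzyl (1R,2E)-2,3-didehydrogravicycle
Product: 15 tri-O-benzyl-(R)-gravicycle
Conditions: 2-nitrobenzenesulfonylhydrazide (excess, in portions), Et3N, CH2Cl2, rt
Reagents that add atoms: none
Why: Diimide reduction, in which HN=NH released from the sulfonylhydrazide hands two hydrogens to C2=C3 through a concerted six-centre syn transfer with no metal, cation or π-allyl intermediate, so the doubly activated C1–O bond, its configuration (still R, since the ring B carbon outranks C2 before and after) and the benzyl ethers are preserved while Et3N traps the sulfinic acid.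

Step 9
Reactants: 15 tri-O-benzyl-(R)-gravicycle
Product: 16 (R)-gravicycle
Conditions: H2 (1 atm), 10% Pd/C, EtOAc/EtOH, rt, acid-free; stopped as soon as the third benzyl group is gone
Reagents that add atoms: none
Why: Heterogeneous catalytic hydrogenolysis, in which aryl benzyl ethers are cleaved at the unhindered O–CH2Ph bond much faster than a secondary benzylic alcohol loses its poor hydroxide leaving group in an acid-free medium, so three equivalents of H2 should unveil the triphenol with C1 intact.

Compound list
1 | syringaldehyde (4-hydroxy-3,5-dimethoxybenzaldehyde) | O=Cc1cc(OC)c(O)c(OC)c1 | starting material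
2 | (3-bromo-5-methoxyphenyl)boronic acid | COc1cc(Br)cc(c1)B(O)O | starting material
3 | 4-(3-bromo-5-methoxyphenoxy)-3,5-dimethoxybenzaldehyde | O=Cc1cc(OC)c(Oc2cc(OC)cc(Br)c2)c(OC)c1 | intermediate
4 | 4-(3-bromo-5-hydroxyphenoxy)-3,5-dihydroxybenzaldehyde | O=Cc1cc(O)c(Oc2cc(O)cc(Br)c2)c(O)c1 | intermediate
5 | 3,5-bis(benzyloxy)-4-[3-(benzyloxy)-5-bromophenoxy]benzaldehyde | O=Cc1cc(OCc2ccccc2)c(Oc2cc(OCc3ccccc3)cc(Br)c2)c(OCc2ccccc2)c1 | intermediate
6 | 2-{3,5-bis(benzyloxy)-4-[3-(benzyloxy)-5-bromophenoxy]phenyl}-1,3-dioxolane | C1COC(O1)c1cc(OCc2ccccc2)c(Oc2cc(OCc3ccccc3)cc(Br)c2)c(OCc2ccccc2)c1 | intermediate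
7 | 11-bromoundec-1-ene | C=CCCCCCCCCCBr | starting material
8 | 9-(11-bromoundecyl)-9-borabicyclo[3.3.1]nonane (not isolated) | BrCCCCCCCCCCCB1C2CCCC1CCC2 | intermediate
9 | 2-{3,5-bis(benzyloxy)-4-[3-(benzyloxy)-5-(11-bromoundecyl)phenoxy]phenyl}-1,3-dioxolane | BrCCCCCCCCCCCc1cc(OCc2ccccc2)cc(Oc2c(OCc3ccccc3)cc(C3OCCO3)cc2OCc2ccccc2)c1 | intermediate
10 | 2-{3,5-bis(benzyloxy)-4-[3-(benzyloxy)-5-(tridec-12-yn-1-yl)phenoxy]phenyl}-1,3-dioxolane (not isolated) | C#CCCCCCCCCCCCc1cc(OCc2ccccc2)cc(Oc2c(OCc3ccccc3)cc(C3OCCO3)cc2OCc2ccccc2)c1 | intermediate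
11 | 3,5-bis(benzyloxy)-4-[3-(benzyloxy)-5-(tridec-12-yn-1-yl)phenoxy]benzaldehyde (ynal) | O=Cc1cc(OCc2ccccc2)c(Oc2cc(OCc3ccccc3)cc(CCCCCCCCCCCC#C)c2)c(OCc2ccccc2)c1 | intermediate
12 | 3,5-bis(benzyloxy)-4-{3-(benzyloxy)-5-[(E)-13-(dicyclohexylboranyl)tridec-12-en-1-yl]phenoxy}benzaldehyde (not isolated) | O=Cc1cc(OCc2ccccc2)c(Oc2cc(OCc3ccccc3)cc(CCCCCCCCCCC/C=C/B(C3CCCCC3)C3CCCCC3)c2)c(OCc2ccccc2)c1 | intermediate
13 | (E)-alkenyl(ethyl)zinc derived from 12, zinc on the terminal alkene carbon (not isolated) | O=Cc1cc(OCc2ccccc2)c(Oc2cc(OCc3ccccc3)cc(CCCCCCCCCCC/C=C/[Zn]CC)c2)c(OCc2ccccc2)c1 | intermediate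
14 | tri-O-benzyl (1R,2E)-2,3-didehydrogravicycle (macrocyclic allylic alcohol) | C(c1ccccc1)Oc1cc2cc(c1)Oc1c(OCc3ccccc3)cc(cc1OCc1ccccc1)[C@H](O)/C=C/CCCCCCCCCCC2 | intermediate
15 | tri-O-benzyl-(R)-gravicycle | C(c1ccccc1)Oc1cc2cc(c1)Oc1c(OCc3ccccc3)cc(cc1OCc1ccccc1)[C@H](O)CCCCCCCCCCCCC2 | intermediate
16 | (R)-gravicycle | Oc1cc2cc(c1)Oc1c(O)cc(cc1O)[C@H](O)CCCCCCCCCCCCC2 | target

Total step count: 9. Longest linear sequence: 9 steps (1 or 2 to 16); 7 enters at step 5.

Steps most likely to fail

Step 7 (macrocyclisation).
- **What may go wrong:** the borane may reduce the formyl group before the alkyne is consumed. The alkenylzinc may add between molecules faster than within one, so that oligomers grow. Ethyl may transfer in place of alkenyl. Ligand-free addition may erode the facial selectivity.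
- **Fallback:** it makes the same C1–C2 bond but separates ring closure from stereocontrol, and it sets out from 10, which is isolated instead of being hydrolysed.
 - Hydrozirconation–iodination (Cp2Zr(H)Cl, THF, rt; then I2) gives the (E)-vinyl iodide acetal F1.
 - 2 M HCl/THF gives the iodo aldehyde F2.
 - A Nozaki–Hiyama–Kishi macrocyclisation (CrCl2, 1% NiCl2, DMSO/THF, slow addition) gives the racemic macrocyclic allylic alcohol F3.
 - Diimide as in step 8 gives the racemic saturated carbinol F4.
 - Dess–Martin periodinane gives the macrocyclic aryl alkyl ketone F5.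
 - Corey–Bakshi–Shibata reduction ((S)-2-methyl-CBS-oxazaborolidine, BH3·SMe2, toluene, −20 °C) distinguishes aryl from n-alkyl reliably and should set (R)-C1.
- **Return:** the path comes back to the route at 15.

Step 1 (diaryl ether).
- **What may go wrong:** C–O bond formation at the crowded, weakly nucleophilic phenoxide may be so slow that protodeboronation and oxidative hydroxylation of the boronic acid outrun the coupling.
- **Fallback:** it replaces copper and boron by metal-free ligand coupling on trivalent iodine and sets out from 1.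
 - Purchased 1-bromo-3-iodo-5-methoxybenzene F6 is converted in one pot (mCPBA, TsOH·H2O, MeCN; then 1,3,5-trimethoxybenzene) into (3-bromo-5-methoxyphenyl)(2,4,6-trimethoxyphenyl)iodonium tosylate F7.
 - The potassium phenoxide of 1 (K2CO3, toluene, 55 °C) attacks iodine, and the less electron-rich aryl group is transferred to oxygen. This process is little affected by ortho substituents on the phenol.
- **Return:** the path comes back to the route at 3.

Step 9 (global debenzylation).
- **What may go wrong:** hydrogenolytic loss of the benzylic C1–O bond may compete with removal of the last benzyl ether.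
- **Fallback:** it masks the carbinol before the reduction and sets out from 15.
 - TBSCl, imidazole, DMF gives the C1 tert-butyldimethylsilyl ether F8, whose bulky siloxy group keeps C1 away from the catalyst surface.
 - H2, Pd/C, EtOAc gives the triphenol silyl ether F9.
 - TBAF/AcOH, THF removes the silyl group.
- **Return:** the path comes back to the route at 16.

Further compounds
F1 | step 7 | 2-{3,5-bis(benzyloxy)-4-[3-(benzyloxy)-5-((E)-13-iodotridec-12-en-1-yl)phenoxy]phenyl}-1,3-dioxolane | I/C=C/CCCCCCCCCCCc1cc(OCc2ccccc2)cc(Oc2c(OCc3ccccc3)cc(C3OCCO3)cc2OCc2ccccc2)c1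
F2 | step 7 | 3,5-bis(benzyloxy)-4-[3-(benzyloxy)-5-((E)-13-iodotridec-12-en-1-yl)phenoxy]benzaldehyde | O=Cc1cc(OCc2ccccc2)c(Oc2cc(OCc3ccccc3)cc(CCCCCCCCCCC/C=C/I)c2)c(OCc2ccccc2)c1
F3 | step 7 | racemic tri-O-benzyl (E)-2,3-didehydrogravicycle | C(c1ccccc1)Oc1cc2cc(c1)Oc1c(OCc3ccccc3)cc(cc1OCc1ccccc1)C(O)/C=C/CCCCCCCCCCC2
F4 | step 7 | racemic tri-O-benzylgravicycle | C(c1ccccc1)Oc1cc2cc(c1)Oc1c(OCc3ccccc3)cc(cc1OCc1ccccc1)C(O)CCCCCCCCCCCCC2
F5 | step 7 | tri-O-benzyl-1-oxo macrocycle (C1 ketone) | C(c1ccccc1)Oc1cc2cc(c1)Oc1c(OCc3ccccc3)cc(cc1OCc1ccccc1)C(=O)CCCCCCCCCCCCC2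
F6 | step 1 | 1-bromo-3-iodo-5-methoxybenzene (purchased) | COc1cc(Br)cc(I)c1
F7 | step 1 | (3-bromo-5-methoxyphenyl)(2,4,6-trimethoxyphenyl)iodonium tosylate | COc1cc(Br)cc(c1)[I+]c1c(OC)cc(OC)cc1OC.Cc1ccc(cc1)S(=O)(=O)[O-]
F8 | step 9 | tri-O-benzyl-(R)-gravicycle C1 tert-butyldimethylsilyl ether | C(c1ccccc1)Oc1cc2cc(c1)Oc1c(OCc3ccccc3)cc(cc1OCc1ccccc1)[C@H](O[Si](C)(C)C(C)(C)C)CCCCCCCCCCCCC2
F9 | step 9 | (R)-gravicycle C1 tert-butyldimethylsilyl ether | Oc1cc2cc(c1)Oc1c(O)cc(cc1O)[C@H](O[Si](C)(C)C(C)(C)C)CCCCCCCCCCCCC2
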